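Abbreviations: prenyl = 3-methylbut-2-en-1-yl; MOM = methoxymethyl. Locants C2, C3, C3a, C6, C7, O1 refer to the benzofuran; primed locants refer to the pendant aryl ring (ring B).

## Analysis of the target

Eryvarin Q (22) is a 2-aryl-1-benzofuran-3-carbaldehyde: a benzo ring (ring A) fused to a furan, with a resorcinol-derived aryl group (ring B) on C2 and a formyl group on C3. Ring A carries a hydroxyl at C6 and a prenyl group at C7, between that hydroxyl and O1; ring B carries hydroxyls at C2′ and C4′ and a prenyl group at C5′, which is para to the C2′ hydroxyl and not between the two oxygens. The molecule has no stereocentre and is achiral, so stereochemistry can appear only in intermediates. The sensitive elements are the two ortho-prenylphenol pairs (acid closes them to 2,2-dimethylchromans, hydride-abstracting oxidants to chromenes), the electron-rich rings, and the aldehyde, which sits beside the C2′ hydroxyl and can close to a six-membered lactol or acetal. The difficulty lies in placing two prenyl groups at defined, different positions of two resorcinol rings and in building a fully substituted furan with an aryl group next to a carbonyl carbon, all under conditions that spare the prenyl groups. The strategy rests on how the furan atoms are bonded: C2 is attached to O1 and to ring B, so it is the benzylic carbon of an aryl benzyl ether, and C3 is attached to C3a and to a carbonyl carbon, so it is the ketone carbon of an aryl α-keto ester. O1–C2, C3–C3a and C3–CHO therefore already exist in an ortho-(benzyloxy)aryl glyoxylate, and only the C2–C3 bond is missing; it joins a CH2 with weak C–H bonds to a ketone that can be excited with light.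

## Retrosynthetic reasoning

**22 from 20.** The three phenols are unmasked last by cleaving the three aryl O–CH2 bonds of the MOM acetals of 20. The acetal is chosen because it also directs the metalation that places the C7 prenyl group and survives organolithium reagents, base, hydride, light and mild oxidation. The forward step must free three phenols without closing either prenyl group onto its neighbouring oxygen and without locking the aldehyde into an acetal with the C2′ hydroxyl.

**20 from 21 from 19.** The formyl carbon is traced back to a methyl ester. The C3 carbon is thus carried through the ring construction at the carboxyl level, where it is inert, and is brought to the aldehyde by full hydride reduction to 21 followed by a mild oxidation of the heteroaryl carbinol. Partial reduction of the conjugated ester is not relied on.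

**19 from 17.** The C2=C3 double bond is disconnected to the tertiary alcohol 17 by adding water across it. Forward, sulfonylation to 18 and elimination aromatise the furan. Both stereocentres of 17 disappear, so their relative configuration need not be controlled.

**17 from 15.** This is the central cut, C2–C3. In 15 the two carbons are a ketone carbon and an ether CH2 held five atoms apart by the ortho arrangement. Light turns the ketone into an oxygen-centred radical that takes a hydrogen from that CH2, and biradical 16 closes the ring. No base, acid, metal or oxidant meets the prenyl groups, and the reacting C–H is selected by geometry, not by a reagent.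

**15 from 9 and 14.** The O–CH2 ether bond is cut next, giving a phenol (ring A) and a benzylic alcohol (ring B), each already prenylated. They are joined by a redox condensation that activates the alcohol only in the flask. Converting 14 into a benzylic halide first is avoided, because a benzylic carbon with ortho and para oxygen donors ionises easily and is attacked by the neighbouring acetal oxygen, so such a halide would be hard to purify or store.

**9 from 8, and 8 from 5 and 6.** The free phenol of 9 comes from 8 by removing only the acetal ortho to the ketone, which the carbonyl group itself makes the more labile one. The aryl–CO bond of 8 is cut to aryllithium 7 and the diester 6, which supplies both carbonyl carbons in one piece. The lithium is placed by exchange of the bromine of 5. A directed ring lithiation of a prenylated arene without the bromine would compete with removal of a proton from the benzylic and allylic CH2 of the prenyl group; halogen–lithium exchange is faster than any deprotonation and fixes the site.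

**5 from 2 and 3, and 2 from 1.** The aryl–CH2 bond of the ring A prenyl group is cut at the carbon between the two oxygens. That position is the most acidic one of 2, so a hindered amide base gives aryllithium 4 without disturbing the bromine, and allylation with 3 follows. Compound 2 is the bis-acetal of commercial 1, whose bromine marks the future C3a from the outset.

**14 from 12 and 13, 12 from 11, 11 from 10.** On ring B the prenyl group must go para to one oxygen and not between the two, where deprotonation would put it. Its position is therefore fixed by the bromine of commercial 10 and the aryl–CH2 bond is made by palladium-catalysed coupling with the allylboronate 13 under linear-selective conditions. The aldehyde of 10 supplies the benzylic carbon (the future C2); it is reduced to 12 before the coupling so that the hydroxide base meets no aldehyde. Protection of both phenols (11) comes first.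

## Alternatives that were turned down

Alternative 1: Both aryl–CH2 bonds of the prenyl groups are disconnected together, back to the bis(1,1-dimethylallyl) ether A2 of a preformed benzofuran aldehyde. Forward, heating A2 in xylene would bring about two aromatic Claisen rearrangements and deliver the 2′-O-MOM ether of the target, A1. In its favour, both prenyl groups arrive in one thermal step without organometallic reagents, and only one acetal remains to be removed; on prenyl step economy it is stronger than the chosen route. Against it, the C4′ ether of ring B has two free ortho positions, and the one between the two oxygens (C3′) is normally at least competitive with C5′, which the target needs. On ring A, C5 competes with C7. Two tertiary allyl aryl ethers are awkward to make and ionise readily, and the hot ortho-prenylphenols can go on to cyclic ethers. The benzofuran aldehyde core must still be built by other means, so the hardest bond of the molecule is not addressed. The chosen route instead fixes both prenyl positions unambiguously at carbons marked by a bromine or by the most acidic ring proton.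

Alternative 2: The C2–C1′ bond is disconnected, with the formyl carbon and the C2′ oxygen tied together as a lactone; the precursor is the 2-bromoaryl benzofuran-3-carboxylate A4. Forward, Pd(OAc)2 with PCy3·HBF4, K2CO3 and pivalic acid would insert zerovalent palladium into the C–Br bond and arylate the benzofuran C2–H through a concerted metalation–deprotonation, closing the six-membered lactone of the coumestan A3. The lactone would then be reduced to the lactol level and the acetals removed. In its favour, intramolecular direct arylation to coumestans is well established, the regiochemistry of the new bond is certain, and the lactone holds the aldehyde carbon and the C2′ oxygen in one robust group; on precedent and scalability of the ring-forming step it is stronger than a photoreaction. Against it, the aryl ester tether is exposed to carbonate at high temperature, and it prefers the conformation that holds the bromide away from C2. Two prenyl groups must also survive hot palladium hydride chemistry without double-bond migration or Heck-type reaction. The lactone must be stopped at the lactol level, and A4 requires a prenylated benzofuran-3-carboxylic acid, so the furan has to be made separately first. The chosen route builds the furan itself from two simple arenes and exposes the prenyl groups only to light at room temperature.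

Alternative 3: The target is traced to the isoflav-3-ene A6, whose chromene ring is opened oxidatively. Forward, DDQ in wet dioxane would abstract hydride from the OCH2 of A6, the free phenol of the 3-aryl group would add to C4 to form the furan, and a second hydride abstraction followed by attack of water would open the pyran to the phenol and the aldehyde of A5. In that cascade the 3-aryl group of A6 becomes ring A and the chromene benzo ring becomes ring B. In its favour, the route is plausibly biomimetic and sets furan, aldehyde and C2′ phenol in a single operation; on brevity of the endgame it is stronger than the chosen route. Against it, the phenol that must add to C4 sits ortho to a prenyl group, and DDQ is the standard reagent for closing exactly such pairs to 2,2-dimethylchromenes. The benzylic–allylic CH2 groups of both prenyl units are themselves hydride donors. The cascade has to stop after two abstractions, although the lactol stage can be oxidised further to the lactone level. A6 itself needs a long isoflavonoid sequence with both prenyl groups in place. The chosen route uses no oxidant until a surface oxidation of one carbinol, and carries C3 at a defined oxidation level throughout.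

Key step: step 9

Remark: eryvarin Q is taken as the open 2′-hydroxy aldehyde drawn for the target; the cyclic lactol is treated as a minor tautomer that returns to the aldehyde on aqueous work-up.

## Route

Step 1
Reactants: 1 4-bromoresorcinol (4-bromobenzene-1,3-diol)
Product: 2 1-bromo-2,4-bis(methoxymethoxy)benzene
Conditions: MOMCl, i-Pr2NEt, CH2Cl2, 0 °C → rt
Reagents that add atoms: chloromethyl methyl ether (MOMCl), COCCl
Why: O-alkylation of both phenols by the reactive α-chloro ether under amine base (Williamson type); the two acetals later flank and acidify the ring position that receives the prenyl group.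

Step 2
Reactants: 2 1-bromo-2,4-bis(methoxymethoxy)benzene; 3 prenyl bromide (1-bromo-3-methylbut-2-ene)
Product: 5 1-bromo-2,4-bis(methoxymethoxy)-3-prenylbenzene, via aryllithium 4 (not isolated)
Conditions: 2,2,6,6-tetramethylpiperidine, n-BuLi, THF, −78 → 0 °C; 2, −78 °C; CuBr·SMe2 (10 mol %), 3, −78 → 0 °C
Reagents that add atoms: prenyl bromide (3), CC(C)=CCBr
Why: Directed ortho-metalation: the hindered lithium amide removes the proton flanked by the two acetal oxygens and does not exchange the bromine; the lithium ends up meta to bromine, so neither aryne formation nor halogen migration is favoured. Copper-catalysed allylic substitution of 3 by aryllithium 4 should occur at the primary carbon (SN2, not SN2′) and give the linear prenyl group.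

Step 3
Reactants: 5 1-bromo-2,4-bis(methoxymethoxy)-3-prenylbenzene; 6 dimethyl oxalate
Product: 8 methyl 2-[2,4-bis(methoxymethoxy)-3-prenylphenyl]-2-oxoacetate, via aryllithium 7 (not isolated)
Conditions: n-BuLi, THF, −78 °C; inverse addition to 6 (3 equiv), THF, −78 °C; NH4Cl aq
Reagents that add atoms: dimethyl oxalate (6), COC(=O)C(=O)OC
Why: Bromine–lithium exchange is faster than deprotonation of the benzylic/allylic CH2 and places lithium at the future C3a. Acylation of aryllithium 7 by excess oxalate diester at low temperature gives a chelated tetrahedral adduct that collapses only on quenching, so the new ketone is not attacked a second time.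

Step 4
Reactants: 8 methyl 2-[2,4-bis(methoxymethoxy)-3-prenylphenyl]-2-oxoacetate
Product: 9 methyl 2-[2-hydroxy-4-(methoxymethoxy)-3-prenylphenyl]-2-oxoacetate
Conditions: p-TsOH·H2O (cat.), MeOH, 0 °C → rt, stopped at mono-cleavage; NaHCO3 aq
Reagents that add atoms: none
Why: Acid-catalysed acetal exchange with methanol. The acetal ortho to the ketone should go first: its two neighbours twist it out of conjugation, the carbonyl oxygen assists protonation, and the released phenol is held in a hydrogen bond to the ketone, whereas the para acetal is deactivated by conjugation with the keto ester. Catalytic acid at room temperature should be too mild to add the phenol across the prenyl double bond.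

Step 5
Reactants: 10 5-bromo-2,4-dihydroxybenzaldehyde
Product: 11 5-bromo-2,4-bis(methoxymethoxy)benzaldehyde
Conditions: MOMCl, i-Pr2NEt, CH2Cl2, 0 → 40 °C
Reagents that add atoms: chloromethyl methyl ether (MOMCl), COCCl
Why: O-alkylation of both phenols; excess reagent and gentle warming are used because the C2 hydroxyl is hydrogen-bonded to the aldehyde.

Step 6
Reactants: 11 5-bromo-2,4-bis(methoxymethoxy)benzaldehyde
Product: 12 [5-bromo-2,4-bis(methoxymethoxy)phenyl]methanol
Conditions: NaBH4, MeOH–THF, 0 °C
Reagents that add atoms: none
Why: Chemoselective borohydride reduction of the aldehyde; the aryl bromide and the acetals are inert. Reducing before the coupling keeps the aldehyde away from the hydroxide base of step 7.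

Step 7
Reactants: 12 [5-bromo-2,4-bis(methoxymethoxy)phenyl]methanol; 13 prenylboronic acid pinacol ester (4,4,5,5-tetramethyl-2-prenyl-1,3,2-dioxaborolane)
Product: 14 [2,4-bis(methoxymethoxy)-5-prenylphenyl]methanol
Conditions: [1,3-bis(2,6-di(pentan-3-yl)phenyl)imidazol-2-ylidene](3-chloropyridine)palladium dichloride (2 mol %), KOH aq (5 M), THF, 70 °C
Reagents that add atoms: prenylboronic acid pinacol ester (13), CC(C)=CCB1OC(C)(C)C(C)(C)O1
Why: Suzuki–Miyaura coupling of an aryl bromide with an allylboronate. With the very bulky carbene ligand the allyl group should be transferred to the aryl group through its primary terminus, giving the linear prenyl arene and not the reverse-prenyl isomer. The free benzylic alcohol and the acetals tolerate aqueous hydroxide.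

Step 8
Reactants: 9 methyl 2-[2-hydroxy-4-(methoxymethoxy)-3-prenylphenyl]-2-oxoacetate; 14 [2,4-bis(methoxymethoxy)-5-prenylphenyl]methanol
Product: 15 methyl 2-[2-{[2,4-bis(methoxymethoxy)-5-prenylphenyl]methoxy}-4-(methoxymethoxy)-3-prenylphenyl]-2-oxoacetate
Conditions: PPh3, DIAD, THF, 0 °C → rt, amber glassware
Reagents that add atoms: none
Why: Mitsunobu etherification: the ortho-acyl phenol is acidic enough to protonate the betaine, and its phenoxide displaces the oxyphosphonium group of the primary benzylic alcohol by SN2. The doubly oxygen-activated benzylic carbon is activated only in the flask, so no labile benzylic halide has to be isolated.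

Step 9
Reactants: 15 methyl 2-[2-{[2,4-bis(methoxymethoxy)-5-prenylphenyl]methoxy}-4-(methoxymethoxy)-3-prenylphenyl]-2-oxoacetate
Product: 17 methyl 2-[2,4-bis(methoxymethoxy)-5-prenylphenyl]-3-hydroxy-6-(methoxymethoxy)-7-prenyl-2,3-dihydro-1-benzofuran-3-carboxylate (racemic cis/trans mixture), via 1,5-biradical 16 (not isolated)
Conditions: hν (350 nm, Pyrex), degassed MeCN (5 mM), 20 °C
Reagents that add atoms: none
Why: Excitation of the aryl α-keto ester and intersystem crossing give a triplet whose carbonyl oxygen abstracts a hydrogen from the ortho ArCH2O group through a seven-membered transition state (1,6-hydrogen transfer), giving 1,5-biradical 16. After spin inversion the ketyl carbon (future C3) and the oxygen- and aryl-stabilised benzylic carbon (future C2) combine, which forms the C2–C3 bond and closes the dihydrofuran ring. The closest known reaction type is the Norrish–Yang photocyclisation of alkyl ortho-(benzyloxy)phenylglyoxylates to 2-aryl-3-hydroxy-2,3-dihydrobenzofuran-3-carboxylates. The ring closes by radical–radical combination of a 1,5-biradical, a five-membered closure with no polar trajectory to satisfy. The two new stereocentres, C2 and C3, form without control and as racemates, which is acceptable because step 10 removes both. The selectivity needed is abstraction at the ether CH2 and not at a prenyl allylic CH2, an acetal CH2 or the ester methyl: only the ether CH2 reaches the carbonyl oxygen through a seven-membered array, its C–H bond is the weakest in the molecule (α to oxygen and benzylic to a dialkoxyaryl ring), the methyl ester offers only strong primary C–H bonds, and both prenyl groups sit meta to the reacting centres. The product no longer contains the keto chromophore and should be stable at 350 nm.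

Step 10
Reactants: 17 methyl 2-[2,4-bis(methoxymethoxy)-5-prenylphenyl]-3-hydroxy-6-(methoxymethoxy)-7-prenyl-2,3-dihydro-1-benzofuran-3-carboxylate
Product: 19 methyl 2-[2,4-bis(methoxymethoxy)-5-prenylphenyl]-6-(methoxymethoxy)-7-prenyl-1-benzofuran-3-carboxylate, via tertiary mesylate 18 (not isolated)
Conditions: MsCl, Et3N, CH2Cl2, 0 °C → rt
Reagents that add atoms: none
Why: Sulfene-mediated mesylation of the tertiary alcohol, then loss of methanesulfonate and the C2 proton (E2 where H and leaving group are anti, ionisation assisted by O1 and the para oxygen otherwise). Aromatisation to the furan drives both diastereomers to the same product and removes both stereocentres.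

Step 11
Reactants: 19 methyl 2-[2,4-bis(methoxymethoxy)-5-prenylphenyl]-6-(methoxymethoxy)-7-prenyl-1-benzofuran-3-carboxylate
Product: 21 {2-[2,4-bis(methoxymethoxy)-5-prenylphenyl]-6-(methoxymethoxy)-7-prenyl-1-benzofuran-3-yl}methanol, via aldehyde 20 (not isolated)
Conditions: i-Bu2AlH (3 equiv), CH2Cl2, −78 → 0 °C; potassium sodium tartrate aq
Reagents that add atoms: none
Why: Two hydride transfers reduce the conjugated ester through aldehyde 20 to the primary alcohol. Stopping at the aldehyde is unreliable for this vinylogous carbonate, so full reduction is accepted and the oxidation level is reset in step 12, where 20 is isolated; acetals and prenyl alkenes are inert.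

Step 12
Reactants: 21 {2-[2,4-bis(methoxymethoxy)-5-prenylphenyl]-6-(methoxymethoxy)-7-prenyl-1-benzofuran-3-yl}methanol
Product: 20 2-[2,4-bis(methoxymethoxy)-5-prenylphenyl]-6-(methoxymethoxy)-7-prenyl-1-benzofuran-3-carbaldehyde
Conditions: MnO2 (activated, excess), CH2Cl2, rt
Reagents that add atoms: none
Why: Surface oxidation of a heteroaryl carbinol (benzylic/allylic type) by MnO2; isolated trisubstituted alkenes and aryl ethers are untouched and the aldehyde is not oxidised further.

Step 13
Reactants: 20 2-[2,4-bis(methoxymethoxy)-5-prenylphenyl]-6-(methoxymethoxy)-7-prenyl-1-benzofuran-3-carbaldehyde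
Product: 22 eryvarin Q, 2-(2,4-dihydroxy-5-prenylphenyl)-6-hydroxy-7-prenyl-1-benzofuran-3-carbaldehyde
Conditions: HCl aq (3 M), MeOH–THF, 40 °C; then H2O, rt
Reagents that add atoms: none
Why: Specific-acid-catalysed cleavage of the three aryl acetals. Methanol captures the methoxymethyl cation as dimethoxymethane, so no formaldehyde is left to attack the resorcinol rings, and the final dilution with water should return any methyl acetal of the aldehyde to the formyl group. Dilute acid at 40 °C is chosen to stay below the conditions that close ortho-prenylphenols to chromans.

## Compound list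

1 | 4-bromoresorcinol (4-bromobenzene-1,3-diol) | Oc1ccc(Br)c(O)c1 | starting material
2 | 1-bromo-2,4-bis(methoxymethoxy)benzene | COCOc1ccc(Br)c(OCOC)c1 | intermediate
3 | prenyl bromide (1-bromo-3-methylbut-2-ene) | CC(C)=CCBr | starting material
4 | [3-bromo-2,6-bis(methoxymethoxy)phenyl]lithium (not isolated) | [Li]c1c(OCOC)ccc(Br)c1OCOC | intermediate
5 | 1-bromo-2,4-bis(methoxymethoxy)-3-prenylbenzene | CC(C)=CCc1c(OCOC)ccc(Br)c1OCOC | intermediate
6 | dimethyl oxalate | COC(=O)C(=O)OC | starting material
7 | [2,4-bis(methoxymethoxy)-3-prenylphenyl]lithium (not isolated) | [Li]c1ccc(OCOC)c(CC=C(C)C)c1OCOC | intermediate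
8 | methyl 2-[2,4-bis(methoxymethoxy)-3-prenylphenyl]-2-oxoacetate | COC(=O)C(=O)c1ccc(OCOC)c(CC=C(C)C)c1OCOC | intermediate
9 | methyl 2-[2-hydroxy-4-(methoxymethoxy)-3-prenylphenyl]-2-oxoacetate | COC(=O)C(=O)c1ccc(OCOC)c(CC=C(C)C)c1O | intermediate
10 | 5-bromo-2,4-dihydroxybenzaldehyde | O=Cc1cc(Br)c(O)cc1O | starting material
11 | 5-bromo-2,4-bis(methoxymethoxy)benzaldehyde | O=Cc1cc(Br)c(OCOC)cc1OCOC | intermediate
12 | [5-bromo-2,4-bis(methoxymethoxy)phenyl]methanol | OCc1cc(Br)c(OCOC)cc1OCOC | intermediate
13 | prenylboronic acid pinacol ester (4,4,5,5-tetramethyl-2-prenyl-1,3,2-dioxaborolane) | CC(C)=CCB1OC(C)(C)C(C)(C)O1 | starting material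
14 | [2,4-bis(methoxymethoxy)-5-prenylphenyl]methanol | OCc1cc(CC=C(C)C)c(OCOC)cc1OCOC | intermediate
15 | methyl 2-[2-{[2,4-bis(methoxymethoxy)-5-prenylphenyl]methoxy}-4-(methoxymethoxy)-3-prenylphenyl]-2-oxoacetate | COC(=O)C(=O)c1ccc(OCOC)c(CC=C(C)C)c1OCc1cc(CC=C(C)C)c(OCOC)cc1OCOC | intermediate
16 | 1,5-biradical from 15: ketyl radical at the former ketone carbon, benzylic radical at the ether carbon (not isolated) | COC(=O)[C](O)c1ccc(OCOC)c(CC=C(C)C)c1O[CH]c1cc(CC=C(C)C)c(OCOC)cc1OCOC | intermediate
17 | methyl 2-[2,4-bis(methoxymethoxy)-5-prenylphenyl]-3-hydroxy-6-(methoxymethoxy)-7-prenyl-2,3-dihydro-1-benzofuran-3-carboxylate, racemic mixture of cis and trans diastereomers | COC(=O)C1(O)C(c2cc(CC=C(C)C)c(OCOC)cc2OCOC)Oc2c(CC=C(C)C)c(OCOC)ccc21 | intermediate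
18 | 3-O-methanesulfonate of 17, mixture of diastereomers (not isolated) | COC(=O)C1(OS(C)(=O)=O)C(c2cc(CC=C(C)C)c(OCOC)cc2OCOC)Oc2c(CC=C(C)C)c(OCOC)ccc21 | intermediate
19 | methyl 2-[2,4-bis(methoxymethoxy)-5-prenylphenyl]-6-(methoxymethoxy)-7-prenyl-1-benzofuran-3-carboxylate | COC(=O)c1c(-c2cc(CC=C(C)C)c(OCOC)cc2OCOC)oc2c(CC=C(C)C)c(OCOC)ccc12 | intermediate
20 | 2-[2,4-bis(methoxymethoxy)-5-prenylphenyl]-6-(methoxymethoxy)-7-prenyl-1-benzofuran-3-carbaldehyde | O=Cc1c(-c2cc(CC=C(C)C)c(OCOC)cc2OCOC)oc2c(CC=C(C)C)c(OCOC)ccc12 | intermediate
21 | {2-[2,4-bis(methoxymethoxy)-5-prenylphenyl]-6-(methoxymethoxy)-7-prenyl-1-benzofuran-3-yl}methanol | OCc1c(-c2cc(CC=C(C)C)c(OCOC)cc2OCOC)oc2c(CC=C(C)C)c(OCOC)ccc12 | intermediate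
22 | eryvarin Q, 2-(2,4-dihydroxy-5-prenylphenyl)-6-hydroxy-7-prenyl-1-benzofuran-3-carbaldehyde (achiral) | CC(C)=CCc1cc(-c2oc3c(CC=C(C)C)c(O)ccc3c2C=O)c(O)cc1O | target

## Step count and risk

Total step count: 13. Longest linear sequence: 10 steps (steps 1–4, then 8–13); ring B is prepared in 3 steps (5–7) and joined in step 8.

**Step 9 (key step).** The most likely failure is an unproductive excited state. The ortho and para oxygen donors on ring A give the triplet π,π* and charge-transfer character, which slows hydrogen abstraction, and the biradical can return the hydrogen and regenerate 15. Slower competing processes could then take over: addition of the excited carbonyl to a prenyl double bond, remote abstraction at an allylic or acetal CH2, or bimolecular photoreduction if the solution is too concentrated. Fallback, from 14 and 9, returning at 19: the C2–C3 bond is made reductively in the ground state. Alcohol 14 is oxidised with MnO2 to 2,4-bis(methoxymethoxy)-5-prenylbenzaldehyde F1 and then with NaClO2/NaH2PO4 and 2-methylbut-2-ene (Pinnick) to 2,4-bis(methoxymethoxy)-5-prenylbenzoic acid F2. Phenol 9 is acylated with F2 (carbodiimide, DMAP) to the aryl ester 6-(2-methoxy-2-oxoacetyl)-3-(methoxymethoxy)-2-prenylphenyl 2,4-bis(methoxymethoxy)-5-prenylbenzoate F3. A McMurry-type intramolecular keto–ester coupling with low-valent titanium (TiCl3, Zn, DME, reflux, pyridine buffer) then joins the ketone carbon to the aryl ester carbon and deoxygenates, giving benzofuran ester 19 directly.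

**Step 4.** Discrimination between the two acetals may be insufficient, so that both are lost, or the freed phenol may add to the prenyl group if the acid is too strong. Fallback, from 8, returning at 9: both acetals are removed deliberately (HCl, MeOH) to give methyl 2-(2,4-dihydroxy-3-prenylphenyl)-2-oxoacetate F4. The C4 hydroxyl alone is then re-protected (MOMCl, 1 equiv, K2CO3, acetone), selectivity coming from the hydrogen bond that holds the C2 hydroxyl on the ketone.

**Step 8.** Coupling at the hindered, hydrogen-bonded phenol may be slow, which gives the betaine time to add to the electrophilic keto group, or the electron-rich oxyphosphonium ion may ionise before it is displaced. Fallback, from 14, returning at 15: the alcohol is converted with MsCl, Et3N and LiCl through [2,4-bis(methoxymethoxy)-5-prenylphenyl]methyl methanesulfonate F5 (not isolated) into 1-(chloromethyl)-2,4-bis(methoxymethoxy)-5-prenylbenzene F6. This is used crude at once to alkylate the potassium phenoxide of 9 (K2CO3, Bu4NI cat., DMF), a Williamson etherification in place of the redox condensation.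

**Step 13.** Protic acid may close a liberated phenol onto the neighbouring prenyl double bond (chroman formation), or the aldehyde may be trapped as a cyclic acetal with the C2′ hydroxyl and methanol. Fallback, from 20, returning at 22: the acetals are exchanged for silyl groups without protic acid. TMSOTf with 2,2′-bipyridyl in MeCN should convert the three aryl acetals into the tris(trimethylsilyl) ether of eryvarin Q F7, the methoxymethyl units being captured by the bipyridyl. Water at neutral pH then hydrolyses the silyl ethers to 22.

**Step 7.** The allyl group may be delivered through its tertiary terminus, giving the 1,1-dimethylallyl isomer, or the electron-rich, ortho-substituted bromide may undergo oxidative addition slowly so that protodeboronation of 13 wins. Fallback, from 12, returning at 14: the alcohol is silylated (TBSCl, imidazole) to tert-butyl{[5-bromo-2,4-bis(methoxymethoxy)phenyl]methoxy}dimethylsilane F8. Bromine–lithium exchange (n-BuLi, THF, −78 °C) gives the aryllithium F9, which is allylated with 3 under CuBr·SMe2 catalysis to the prenylated silyl ether F10. Bu4NF then releases 14.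

## Further compounds

F1 | step 9 | 2,4-bis(methoxymethoxy)-5-prenylbenzaldehyde | O=Cc1cc(CC=C(C)C)c(OCOC)cc1OCOC
F2 | step 9 | 2,4-bis(methoxymethoxy)-5-prenylbenzoic acid | OC(=O)c1cc(CC=C(C)C)c(OCOC)cc1OCOC
F3 | step 9 | 6-(2-methoxy-2-oxoacetyl)-3-(methoxymethoxy)-2-prenylphenyl 2,4-bis(methoxymethoxy)-5-prenylbenzoate | COC(=O)C(=O)c1ccc(OCOC)c(CC=C(C)C)c1OC(=O)c1cc(CC=C(C)C)c(OCOC)cc1OCOC
F4 | step 4 | methyl 2-(2,4-dihydroxy-3-prenylphenyl)-2-oxoacetate | COC(=O)C(=O)c1ccc(O)c(CC=C(C)C)c1O
F5 | step 8 | [2,4-bis(methoxymethoxy)-5-prenylphenyl]methyl methanesulfonate (not isolated) | CS(=O)(=O)OCc1cc(CC=C(C)C)c(OCOC)cc1OCOC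
F6 | step 8 | 1-(chloromethyl)-2,4-bis(methoxymethoxy)-5-prenylbenzene | ClCc1cc(CC=C(C)C)c(OCOC)cc1OCOC
F7 | step 13 | 2-[5-prenyl-2,4-bis(trimethylsilyloxy)phenyl]-7-prenyl-6-(trimethylsilyloxy)-1-benzofuran-3-carbaldehyde | C[Si](C)(C)Oc1ccc2c(C=O)c(-c3cc(CC=C(C)C)c(O[Si](C)(C)C)cc3O[Si](C)(C)C)oc2c1CC=C(C)C
F8 | step 7 | tert-butyl{[5-bromo-2,4-bis(methoxymethoxy)phenyl]methoxy}dimethylsilane | CC(C)(C)[Si](C)(C)OCc1cc(Br)c(OCOC)cc1OCOC
F9 | step 7 | [5-({[tert-butyl(dimethyl)silyl]oxy}methyl)-2,4-bis(methoxymethoxy)phenyl]lithium (not isolated) | [Li]c1cc(CO[Si](C)(C)C(C)(C)C)c(OCOC)cc1OCOC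
F10 | step 7 | tert-butyl{[2,4-bis(methoxymethoxy)-5-prenylphenyl]methoxy}dimethylsilane | CC(C)(C)[Si](C)(C)OCc1cc(CC=C(C)C)c(OCOC)cc1OCOC
A1 | alternative 1 | 2′-O-methoxymethyl eryvarin Q | CC(C)=CCc1cc(-c2oc3c(CC=C(C)C)c(O)ccc3c2C=O)c(OCOC)cc1O
A2 | alternative 1 | 2-{2-(methoxymethoxy)-4-[(2-methylbut-3-en-2-yl)oxy]phenyl}-6-[(2-methylbut-3-en-2-yl)oxy]-1-benzofuran-3-carbaldehyde | C=CC(C)(C)Oc1ccc(-c2oc3cc(OC(C)(C)C=C)ccc3c2C=O)c(OCOC)c1
A3 | alternative 2 | 3,9-bis(methoxymethoxy)-2,10-diprenylcoumestan | O=C1Oc2cc(OCOC)c(CC=C(C)C)cc2-c2oc3c(CC=C(C)C)c(OCOC)ccc3c21
A4 | alternative 2 | 2-bromo-5-(methoxymethoxy)-4-prenylphenyl 6-(methoxymethoxy)-7-prenyl-1-benzofuran-3-carboxylate | O=C(Oc1cc(OCOC)c(CC=C(C)C)cc1Br)c1coc2c(CC=C(C)C)c(OCOC)ccc12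
A5 | alternative 3 | 6-acetoxy-2-(4-acetoxy-2-hydroxy-5-prenylphenyl)-7-prenylbenzofuran-3-carbaldehyde | CC(=O)Oc1cc(O)c(-c2oc3c(CC=C(C)C)c(OC(C)=O)ccc3c2C=O)cc1CC=C(C)C
A6 | alternative 3 | 3-(4-acetoxy-2-hydroxy-3-prenylphenyl)-6-prenyl-2H-chromen-7-yl acetate | CC(=O)Oc1cc2OCC(=Cc2cc1CC=C(C)C)c1ccc(OC(C)=O)c(CC=C(C)C)c1O
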